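The trap in this series is to take the straight line of the summer run, multiply it by the time, and call delta finished too.

| setting | dawn | summer | delta | epsilon | beta | gamma | eta |
|---|---|---|---|---|---|---|---|
| substrate | 0.011 M | 1.3 M | 0.020 M | 0.060 M | 0.20 M | 0.50 M | 1.5 M |
| partner | 1.8 equiv | 1.8 equiv | 1.80 equiv | 1.80 equiv | 1.80 equiv | 1.80 equiv | 1.80 equiv |
| free catalyst | 1 mol% | 1 mol% | 1 mol% | 1 mol% | 1 mol% | 1 mol% | 1 mol% |
| remark | run made earlier | run made earlier |  |  |  |  |  |
| time |  |  | 20 h | 20 h | 20 h | 20 h | 20 h |

| run | time / h | target / % |
|---|---|---|
| dawn | 2.00 | 6.8 |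
| dawn | 4.00 | 13.3 |
| dawn | 6.00 | 19.0 |
| dawn | 8.00 | 25.0 |
| dawn | 10.0 | 30.3 |
| dawn | 12.0 | 36.2 |
| dawn | 15.0 | 42.8 |
| summer | 1.00 | 10.9 |
| summer | 1.50 | 17.0 |
| summer | 2.50 | 27.0 |
| summer | 4.00 | 42.8 |
| summer | 6.00 | 63.6 |
| summer | 10.0 | 100.1 |
| summer | 15.0 | 101.4 |

(each reading ± 0.5 percentage points)

- the analysis behind the earlier runs scatters by 0.5 percentage points, standard deviation
- steps that have been proposed: catalyst intermediate C -> catalyst intermediate D; catalyst intermediate B -> released group + catalyst intermediate C; substrate + catalyst intermediate A <-> catalyst intermediate B; partner + free catalyst -> catalyst intermediate A; catalyst intermediate D -> free catalyst + target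
- "hardly changes" means that all values lie within two and a half points (for a concentration: within two and a half percent of the largest)

* [target] at the end for delta, epsilon, beta, gamma, eta, in this order
* how the row runs (falls, then rises / rises, then falls / falls all the way / hardly changes / rises all the way)

The summer run, read at 6.00 h, converts its charge at a fractional rate of 0.106 h⁻¹; we call this top speed u. Delta carries the same 1 mol%, so over 20 h it has a capacity ut of 2.12, twice the charge. But at 6.00 h the dawn run, at 0.011 M, stood at 19.0%, lower than summer's 63.6% at that time.

So we work with the fraction left, f, and not only the fraction made, x. If speed is uS/(K+S), with S the substrate, then for a charge C integration gives ut = x − (K/C) ln f. The last dawn reading, 42.8% at 15.0 h, gives K = 0.0229 M, the substrate concentration of half speed (the Michaelis constant). This is far below the summer charge, which is why we read u there.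

Delta and epsilon look alike, with the same capacity, but the logarithm is priced at K/C, which is 1.14 in delta and 0.381 in epsilon. Guessing x = 0.7 in delta, our reckoning leaves f = 28.9%, or 0.01422 M of target. Guessing x close to the whole charge in epsilon leaves f = 5.30%, or 0.0568 M of target. By this reckoning epsilon ends with a smaller fraction left than delta. In beta the same reckoning leaves 0.00560%, so we expect the row to rise with the charge.

The forecast gave 0.0143 M, 0.0571 M, 0.2 M, 0.5 M and 1.5 M, rises all the way, holding that “Higher concentrations reach completion”. The flasks give 0.0141 M, 0.0571 M, 0.200 M, 0.500 M and 1.50 M: rises all the way.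

    catalyst intermediate C → catalyst intermediate D (k = 0.380 s⁻¹)
    catalyst intermediate B → released group + catalyst intermediate C (k = 0.00330 s⁻¹)
    substrate + catalyst intermediate A ⇌ catalyst intermediate B (K = 44.0 M⁻¹, k = 0.940 M⁻¹ s⁻¹)
    partner + free catalyst → catalyst intermediate A (k = 11.0 M⁻¹ s⁻¹)
    catalyst intermediate D → free catalyst + target (k = 0.0490 s⁻¹)

In delta at 20.0 h, the exchange between substrate plus catalyst intermediate A and catalyst intermediate B, both ways together, relaxes with a half-life of 0.427 min, shorter than the 0.058 h of catalyst intermediate B passing on to released group and catalyst intermediate C. With K, the 0.005864 M of substrate left in delta at that time puts its speed at 20.4% of u, while delta holds 18.0% of its catalyst as catalyst intermediate B and 80.4% as catalyst intermediate A, its resting state at that moment; the 0.002810 M left in epsilon at the same time puts its speed at 10.9% of u, and epsilon holds 9.62% as catalyst intermediate B.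

(The data were computed from invented constants, and the scatter is random.)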